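The ten-membered carbocycle C1–C10 is hidden in a decalin. Because C8 carries oxygen and C2/C3 of the bridging furanone ring (O–C3=C2–C1–C10) lie at alkyne level, the C3–C8 bond can be a temporary ring-fusion bond. Eschenmoser–Tanabe fragmentation of a C3–C8 epoxy decal-2-one cuts it in one operation, giving the C2≡C3 alkyne and the C8 ketone of a cyclodecynone. The precursor comes from an enantioselective quinone-monoketal Diels–Alder reaction. It already carries C4–C7, C9 and C10 in final form, the cis-fused α-methylene-6,12-lactone, a silylated O9 and a free C10 hydroxyl, so that only O10 can later close the furanone.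

Key step: step 21

Remark: germacranolide numbering is used (C1 furanone carbonyl, C3 its enol-ether carbon, C6 lactone carbinol, C8 angelate carbinol, C11/C12/C13 lactone α-carbon, carbonyl and methylene, C14 on C10, C15 on C4); in the decalins ring A is C1–C2–C3–C8–C9–C10 and ring B is C3–C4–C5–C6–C7–C8.

Step 1
Reactants: 1 pent-1-en-3-one; 2 but-3-en-1-ol
Product: 3 (E)-7-hydroxyhept-4-en-3-one
Conditions: second-generation Hoveyda–Grubbs catalyst, [1,3-bis(2,4,6-trimethylphenyl)imidazolidin-2-ylidene]dichloro(2-isopropoxybenzylidene)ruthenium (2 mol%), CH2Cl2, 40 °C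
Reagents that add atoms: none
Why: Olefin cross-metathesis between an electron-poor enone and an unhindered terminal alkene favours the hetero-coupled E-enone, with ethene as the only by-product.

Step 2
Reactants: 3 (E)-7-hydroxyhept-4-en-3-one
Product: 4 (2Z,4E)-3,7-bis(triisopropylsilyloxy)hepta-2,4-diene
Conditions: iPr3SiOTf (2.3 equiv), Et3N, CH2Cl2, 0 °C
Reagents that add atoms: triisopropylsilyl trifluoromethanesulfonate, CC(C)[Si](C(C)C)(C(C)C)OS(=O)(=O)C(F)(F)F
Why: Soft enolisation with a silyl triflate and triethylamine removes an α′-hydrogen of the ethyl group to give the cross-conjugated (Z)-silyl dienol ether (methyl cis to oxygen, hence outward in the s-cis diene), while the primary alcohol is silylated in the same operation.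

Step 3
Reactants: 5 4-methoxy-2-methylphenol
Product: 6 4,4-dimethoxy-2-methylcyclohexa-2,5-dien-1-one
Conditions: PhI(OAc)2, MeOH, 0 °C
Reagents that add atoms: methanol, CO
Why: Hypervalent-iodine oxidative dearomatisation of a para-methoxyphenol in methanol traps the phenoxonium ion at C4 and gives the quinone monoketal.

Step 4
Reactants: 4 (2Z,4E)-3,7-bis(triisopropylsilyloxy)hepta-2,4-diene; 6 4,4-dimethoxy-2-methylcyclohexa-2,5-dien-1-one
Product: 7 cis-fused Diels–Alder adduct (C9 enone, C2 dimethyl ketal, C5 silyl enol ether)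
Conditions: (S)-1-(2-methylphenyl)-3,3-diphenyltetrahydro-1H,3H-pyrrolo[1,2-c][1,3,2]oxazaborole (20 mol%) activated with HN(SO2CF3)2, CH2Cl2, −78 → −40 °C
Reagents that add atoms: none
Why: In this oxazaborolidinium-catalysed enantioselective Diels–Alder reaction the catalyst binds the only ketone syn to C8–H, the nucleophilic diene terminus C4 bonds to the β-carbon C3 (para rule for a 2-silyloxy diene), and endo addition to the face left open by the (S)-catalyst (its antipode would give the mirror image) sets C3, C4, C7 and C8 with the methyl and the side chain cis to each other and to ring A.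

Step 5
Reactants: 7 cis-fused Diels–Alder adduct
Product: 10 tricyclic ether ketone (C5 ketone; C6–O–C12 tetrahydrofuran cis-fused at C6–C7), via bromo ketone 8 (not isolated), via bromo alcohol 9 (not isolated)
Conditions: NBS, NaHCO3, THF, −78 °C; then Bu4NF, −78 → 0 °C
Reagents that add atoms: none
Why: Electrophilic bromination of the silyl enol ether puts bromine on C6 from the convex face (opposite ring A and the C7 chain), and the C12 alkoxide freed by fluoride displaces it in a 5-exo-tet intramolecular Williamson reaction with inversion, so that O6 ends cis to the C7–C11 bond.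

Step 6
Reactants: 10 tricyclic ether ketone
Product: 11 C5 alcohol (C4 methyl, O5, O6 and C11 all cis)
Conditions: NaBH4, MeOH/CH2Cl2 (1:1), −78 °C
Reagents that add atoms: none
Why: Borohydride reduces the saturated α-alkoxy ketone faster than the hindered enone and adds from the convex face, anti to the C4 methyl and the C6 oxygen (Felkin–Anh), which gives the all-cis C5 alcohol.

Step 7
Reactants: 11 C5 alcohol
Product: 12 C5 tert-butyldimethylsilyl ether
Conditions: tBuMe2SiOTf, 2,6-lutidine, CH2Cl2, −78 °C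
Reagents that add atoms: tert-butyldimethylsilyl trifluoromethanesulfonate, CC(C)(C)[Si](C)(C)OS(=O)(=O)C(F)(F)F
Why: Silylation of a hindered secondary alcohol with a silyl triflate and 2,6-lutidine is fast enough at low temperature to leave the dimethyl ketal untouched.

Step 8
Reactants: 12 C5 tert-butyldimethylsilyl ether
Product: 13 cis-fused ene-dione (C2 and C9 ketones, C1=C10)
Conditions: pyridinium p-toluenesulfonate, acetone/H2O (10:1), rt
Reagents that add atoms: water, O
Why: Mild acid hydrolysis of the dimethyl ketal is much faster than loss of the hindered silyl ether, and the short exposure does not enolise the cis ring fusion.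

Step 9
Reactants: 13 cis-fused ene-dione
Product: 14 C1,C10-diol (both hydroxyls anti to ring B)
Conditions: OsO4 (5 mol%), N-methylmorpholine N-oxide, acetone/H2O, rt
Reagents that add atoms: N-methylmorpholine N-oxide, C[N+]1([O-])CCOCC1; water, O
Why: Catalytic OsO4 syn-dihydroxylation of the C1=C10 ene-dione bond takes place from the convex face of the cis-fused bicycle, anti to ring B, so that O10 and O1 become trans and the C10 methyl cis to the ring-B substituents.

Step 10
Reactants: 14 C1,C10-diol
Product: 16 bis-silyl ether (C1 OSiEt3, C10 OSiMe3), via C1 triethylsilyl ether 15 (not isolated)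
Conditions: Et3SiCl, imidazole, DMF, 0 °C; then Me3SiCl, rt
Reagents that add atoms: chlorotriethylsilane, CC[Si](Cl)(CC)CC; chlorotrimethylsilane, C[Si](C)(C)Cl
Why: Graded silylation: the secondary α-ketol hydroxyl at C1 takes the bulkier silyl group first, after which the tertiary C10 hydroxyl accepts the small trimethylsilyl group, which also shields this α-ketol from periodate in the next step.

Step 11
Reactants: 16 bis-silyl ether
Product: 17 6,12-lactone
Conditions: RuCl3·xH2O (5 mol%), NaIO4, CCl4/MeCN/pH 7 phosphate buffer, rt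
Reagents that add atoms: sodium periodate, [Na+].[O-]I(=O)(=O)=O
Why: RuO4 formed in situ oxidises the ether methylene C12 (more accessible than the C6 methine) to the γ-lactone, a known ether-to-ester oxidation that is safe here because no alkene or free secondary alcohol is present.

Step 12
Reactants: 17 6,12-lactone
Product: 19 C3=C8 ene-dione (ring-fusion alkene), via bis(trimethylsilyl) dienol ether 18 (not isolated)
Conditions: Me3SiOTf, Et3N, CH2Cl2, 0 °C; filtration in pentane; then DDQ, 2,6-lutidine, CH2Cl2, 0 °C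
Reagents that add atoms: none
Why: Soft enolisation gives the conjugated 1,4-bis(silyloxy)-1,3-diene (C9 can enolise only toward C8, C2 prefers the conjugated C3 side), and its two-electron oxidation by DDQ (silyl enol ether dehydrogenation) can only deliver the C3=C8 ene-dione, so no choice between β-hydrogens arises.

Step 13
Reactants: 19 C3=C8 ene-dione
Product: 20 3,8-epoxy-2,9-dione
Conditions: tBuOOH (decane), DBU, CH2Cl2, −20 °C
Reagents that add atoms: tert-butyl hydroperoxide, CC(C)(C)OO
Why: Weitz–Scheffer epoxidation of the doubly activated tetrasubstituted alkene is fast at low temperature, and the peroxide should add anti to the pseudo-axial C4 methyl, on the face of O1 and O10, although the configuration of this epoxide does not reach the target.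

Step 14
Reactants: 20 3,8-epoxy-2,9-dione
Product: 22 epoxy triol (C2, C9 and C10 hydroxyls), via epoxy diol trimethylsilyl ether 21 (not isolated)
Conditions: NaBH4, CeCl3·7H2O, MeOH/THF, −78 → −40 °C; then K2CO3, MeOH, 0 °C
Reagents that add atoms: none
Why: Luche reduction delivers hydride to C9 anti to both adjacent C–O bonds (the epoxide and the pseudo-axial C10–OSiMe3, polar Felkin–Anh), which sets O9 cis to O10 while the C2 carbinol configuration is irrelevant, and potassium carbonate in methanol then cleaves only the trimethylsilyl ether.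

Step 15
Reactants: 22 epoxy triol
Product: 23 9,10-acetonide (C2 hydroxyl free)
Conditions: 2,2-dimethoxypropane, pyridinium p-toluenesulfonate, acetone, rt
Reagents that add atoms: 2,2-dimethoxypropane, COC(C)(C)OC
Why: Acid-catalysed transketalisation forms the five-membered dioxolane only across the cis-1,2-diol O9/O10, which tells the C9 hydroxyl from the C2 hydroxyl.

Step 16
Reactants: 23 9,10-acetonide
Product: 24 Mannich base (C11–CH2NMe2)
Conditions: LiN(iPr)2 (2.3 equiv), THF, −78 °C; then CH2=NMe2+ I−, −78 → −20 °C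
Reagents that add atoms: N,N-dimethylmethyleneiminium iodide (Eschenmoser's salt), C=[N+](C)C.[I-]
Why: With the C2 alkoxide as a spectator, the lithium enolate of the lactone (the only enolisable carbonyl present) undergoes a Mannich reaction with Eschenmoser's salt at C11, whose configuration is lost in the next step.

Step 17
Reactants: 24 Mannich base
Product: 26 α-methylene lactone, via trimethylammonium iodide 25 (not isolated)
Conditions: MeI, THF, rt; then NaHCO3 (aq), CH2Cl2, rt
Reagents that add atoms: none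
Why: N-Methylation followed by base-induced β-elimination of trimethylamine (Hofmann-type, E1cB) unveils the α-methylene lactone.

Step 18
Reactants: 26 α-methylene lactone
Product: 27 epoxy ketone acetonide (C2 ketone)
Conditions: Dess–Martin periodinane, NaHCO3, CH2Cl2, 0 °C → rt
Reagents that add atoms: none
Why: Dess–Martin oxidation converts the only free hydroxyl into the C2 ketone without touching the epoxide or the methylene lactone.

Step 19
Reactants: 27 epoxy ketone acetonide
Product: 28 epoxy ketone triol (C1, C9 and C10 hydroxyls)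
Conditions: AcOH/THF/H2O (3:1:1), 45 °C
Reagents that add atoms: none
Why: Aqueous acetic acid hydrolyses the dioxolane and the triethylsilyl ether but leaves the tert-butyldimethylsilyl ether, the lactone and the epoxy ketone (graded acid deprotection), the acetonide having done its work of distinguishing C9 from C2.

Step 20
Reactants: 28 epoxy ketone triol
Product: 30 epoxy decal-2-one precursor (C1 OSiEt3, C9 OSitBuMe2, C10 OH), via C1 triethylsilyl ether 29 (not isolated)
Conditions: Et3SiOTf (1.05 equiv), 2,6-lutidine, CH2Cl2, −78 °C; then tBuMe2SiOTf, −78 → 0 °C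
Reagents that add atoms: triethylsilyl trifluoromethanesulfonate, CC[Si](CC)(CC)OS(=O)(=O)C(F)(F)F; tert-butyldimethylsilyl trifluoromethanesulfonate, CC(C)(C)[Si](C)(C)OS(=O)(=O)C(F)(F)F
Why: Stepwise silylation: the less hindered α-ketol hydroxyl at C1 takes the triethylsilyl group first, then the second triflate caps the secondary C9 hydroxyl, while the tertiary C10 hydroxyl stays free so that it alone can later close the furanone.

Step 21
Reactants: 30 epoxy decal-2-one precursor
Product: 32 cyclodec-2-yn-8-one (ten-membered ynone precursor with C8 ketone), via tosylhydrazone 31 (not isolated)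
Conditions: p-TolSO2NHNH2 (1.2 equiv), AcOH/CH2Cl2 (1:2), −20 → 0 °C
Reagents that add atoms: none
Why: The hydrazide condenses with the C2 ketone, the hydrazone opens the epoxide at C3 to an azo-alkene carrying the C8 alkoxide, and collapse of that alkoxide cleaves the C3–C8 bond with loss of sulfinate and N2, leaving the C2≡C3 alkyne and the C8 ketone. This is the Eschenmoser–Tanabe fragmentation of an α,β-epoxy ketone, known for ring-fusion epoxy decalones. No ring-closing bond is formed and no stereocentre is created: the ten-membered carbocycle appears because the bond shared by the two six-membered rings is cut. The anti arrangement of the C2–N and C3–C8 bonds across C2=C3 that the cleavage needs is fixed by ring A whichever face carries the epoxide. The step needs condensation at the hindered C2 carbonyl to outrun acid-induced epoxide opening and addition of the hydrazide to the methylene lactone, and C7 and C9 beside the new ketone must not epimerise; cold, weakly acidic, base-free conditions serve both needs.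

Step 22
Reactants: 32 cyclodec-2-yn-8-one
Product: 33 C8 alcohol
Conditions: NaBH4, CeCl3·7H2O, MeOH, −78 °C
Reagents that add atoms: none
Why: Luche reduction of the C8 ketone should follow the polar Felkin–Anh model, hydride adding anti to the C9–O bond of the non-chelating silyl ether to give the 8,9-syn alcohol of the target, while CeCl3 also suppresses conjugate reduction of the methylene lactone.

Step 23
Reactants: 33 C8 alcohol; 34 angelic acid
Product: 36 C8 angelate, via mixed anhydride 35 (not isolated)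
Conditions: 2,4,6-Cl3C6H2COCl, Et3N, toluene, rt; then 33, toluene, 75 °C
Reagents that add atoms: none
Why: Yamaguchi-type esterification through the mixed anhydride with 2,4,6-trichlorobenzoic acid, run without a nucleophilic amine catalyst, acylates the only free secondary hydroxyl and keeps the Z double bond of the angelate.

Step 24
Reactants: 36 C8 angelate
Product: 37 C1 propargylic alcohol
Conditions: pyridinium p-toluenesulfonate, MeOH/CH2Cl2, 0 °C
Reagents that add atoms: none
Why: Mildly acidic methanolysis removes the triethylsilyl ether selectively beside the two tert-butyldimethylsilyl ethers (graded silyl ether cleavage).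

Step 25
Reactants: 37 C1 propargylic alcohol
Product: 39 furanone bis(tert-butyldimethylsilyl) ether, via ynone 38 (not isolated)
Conditions: MnO2, CH2Cl2, rt; filtration; then AuCl3 (5 mol%), CH2Cl2, rt
Reagents that add atoms: none
Why: MnO2 oxidises only the propargylic alcohol, and the resulting ynone is closed by gold-catalysed 5-endo-dig hydroalkoxylation from the tertiary C10 hydroxyl, the only free hydroxyl in the molecule, to give the 3(2H)-furanone without creating a stereocentre.

Step 26
Reactants: 39 furanone bis(tert-butyldimethylsilyl) ether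
Product: 40 CNP0206920.1
Conditions: HF·pyridine, pyridine, THF, 0 °C → rt
Reagents that add atoms: none
Why: Buffered fluoride desilylation frees the C5 and C9 hydroxyls and spares the angelate, the furanone and the methylene lactone.

Compound list

1 | pent-1-en-3-one | C=CC(=O)CC | starting material
2 | but-3-en-1-ol | C=CCCO | starting material
3 | (E)-7-hydroxyhept-4-en-3-one | CCC(=O)/C=C/CCO | intermediate
4 | (2Z,4E)-3,7-bis(triisopropylsilyloxy)hepta-2,4-diene | C/C=C(\O[Si](C(C)C)(C(C)C)C(C)C)/C=C/CCO[Si](C(C)C)(C(C)C)C(C)C | intermediate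
5 | 4-methoxy-2-methylphenol | Cc1cc(OC)ccc1O | starting material
6 | 4,4-dimethoxy-2-methylcyclohexa-2,5-dien-1-one | COC1(OC)C=CC(=O)C(C)=C1 | intermediate
7 | cis-fused Diels–Alder adduct: C9 enone (C1=C10, C10 methyl), C2 dimethyl ketal, C5 triisopropylsilyl enol ether; H3 and H8 cis, C4 methyl and C7 silyloxyethyl chain cis to each other and to ring A | O=C1C(C)=CC(OC)(OC)[C@@H]2[C@H](C)C(O[Si](C(C)C)(C(C)C)C(C)C)=C[C@H](CCO[Si](C(C)C)(C(C)C)C(C)C)[C@H]12 | intermediate
8 | bromo ketone: C5 ketone, C6 bromide trans to the C7 chain | O=C1C(C)=CC(OC)(OC)[C@@H]2[C@H](C)C(=O)[C@@H](Br)[C@H](CCO[Si](C(C)C)(C(C)C)C(C)C)[C@H]12 | intermediate (not isolated)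
9 | bromo alcohol: as 8 with free C12 hydroxyl | O=C1C(C)=CC(OC)(OC)[C@@H]2[C@H](C)C(=O)[C@@H](Br)[C@H](CCO)[C@H]12 | intermediate (not isolated)
10 | tricyclic ether ketone: C5 ketone, C6–O–C12 tetrahydrofuran cis-fused at C6–C7 | O=C1C(C)=CC(OC)(OC)[C@@H]2[C@H](C)C(=O)[C@@H]3OCC[C@@H]3[C@H]12 | intermediate
11 | C5 alcohol: C4 methyl, C5 OH, C6 O and C7–C11 all cis | O=C1C(C)=CC(OC)(OC)[C@@H]2[C@H](C)[C@H](O)[C@@H]3OCC[C@@H]3[C@H]12 | intermediate
12 | C5 tert-butyldimethylsilyl ether of 11 | O=C1C(C)=CC(OC)(OC)[C@@H]2[C@H](C)[C@H](O[Si](C)(C)C(C)(C)C)[C@@H]3OCC[C@@H]3[C@H]12 | intermediate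
13 | cis-fused ene-dione: C2 and C9 ketones, C1=C10 | O=C1C(C)=CC(=O)[C@@H]2[C@H](C)[C@H](O[Si](C)(C)C(C)(C)C)[C@@H]3OCC[C@@H]3[C@H]12 | intermediate
14 | C1,C10-diol: hydroxyls cis to each other and anti to ring B, C10 methyl syn to ring B | O=C1[C@@](C)(O)[C@@H](O)C(=O)[C@@H]2[C@H](C)[C@H](O[Si](C)(C)C(C)(C)C)[C@@H]3OCC[C@@H]3[C@H]12 | intermediate
15 | C1 triethylsilyl ether of 14 | O=C1[C@@](C)(O)[C@@H](O[Si](CC)(CC)CC)C(=O)[C@@H]2[C@H](C)[C@H](O[Si](C)(C)C(C)(C)C)[C@@H]3OCC[C@@H]3[C@H]12 | intermediate (not isolated)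
16 | bis-silyl ether: C1 OSiEt3, C10 OSiMe3 | O=C1[C@@](C)(O[Si](C)(C)C)[C@@H](O[Si](CC)(CC)CC)C(=O)[C@@H]2[C@H](C)[C@H](O[Si](C)(C)C(C)(C)C)[C@@H]3OCC[C@@H]3[C@H]12 | intermediate
17 | 6,12-lactone (cis-fused γ-lactone) of 16 | O=C1[C@@](C)(O[Si](C)(C)C)[C@@H](O[Si](CC)(CC)CC)C(=O)[C@@H]2[C@H](C)[C@H](O[Si](C)(C)C(C)(C)C)[C@@H]3OC(=O)C[C@@H]3[C@H]12 | intermediate
18 | bis(trimethylsilyl) dienol ether: C2(OSiMe3)=C3–C8=C9(OSiMe3) | C[Si](C)(C)OC=1[C@@](C)(O[Si](C)(C)C)[C@@H](O[Si](CC)(CC)CC)C(O[Si](C)(C)C)=C2[C@H](C)[C@H](O[Si](C)(C)C(C)(C)C)[C@@H]3OC(=O)C[C@@H]3C2=1 | intermediate (not isolated)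
19 | C3=C8 ene-dione: C2 and C9 ketones on the ring-fusion alkene | O=C1[C@@](C)(O[Si](C)(C)C)[C@@H](O[Si](CC)(CC)CC)C(=O)C=2[C@H](C)[C@H](O[Si](C)(C)C(C)(C)C)[C@@H]3OC(=O)C[C@@H]3C1=2 | intermediate
20 | 3,8-epoxy-2,9-dione: epoxide on the face of O1 and O10 (expected) | O=C1[C@@](C)(O[Si](C)(C)C)[C@@H](O[Si](CC)(CC)CC)C(=O)[C@]2(O3)[C@H](C)[C@H](O[Si](C)(C)C(C)(C)C)[C@@H]4OC(=O)C[C@@H]4[C@]123 | intermediate
21 | epoxy diol trimethylsilyl ether: C2 and C9 hydroxyls cis to the epoxide, O9 cis to O10 | O[C@H]1[C@@](C)(O[Si](C)(C)C)[C@@H](O[Si](CC)(CC)CC)[C@@H](O)[C@]2(O3)[C@H](C)[C@H](O[Si](C)(C)C(C)(C)C)[C@@H]4OC(=O)C[C@@H]4[C@]123 | intermediate (not isolated)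
22 | epoxy triol: C2, C9 and C10 hydroxyls | O[C@H]1[C@@](C)(O)[C@@H](O[Si](CC)(CC)CC)[C@@H](O)[C@]2(O3)[C@H](C)[C@H](O[Si](C)(C)C(C)(C)C)[C@@H]4OC(=O)C[C@@H]4[C@]123 | intermediate
23 | 9,10-acetonide with free C2 hydroxyl | CC5(C)O[C@H]1[C@@](C)(O5)[C@@H](O[Si](CC)(CC)CC)[C@@H](O)[C@]2(O3)[C@H](C)[C@H](O[Si](C)(C)C(C)(C)C)[C@@H]4OC(=O)C[C@@H]4[C@]123 | intermediate
24 | Mannich base: C11 dimethylaminomethyl lactone (C11 epimers) | CC5(C)O[C@H]1[C@@](C)(O5)[C@@H](O[Si](CC)(CC)CC)[C@@H](O)[C@]2(O3)[C@H](C)[C@H](O[Si](C)(C)C(C)(C)C)[C@@H]4OC(=O)C(CN(C)C)[C@@H]4[C@]123 | intermediate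
25 | trimethylammonium iodide of 24 | CC5(C)O[C@H]1[C@@](C)(O5)[C@@H](O[Si](CC)(CC)CC)[C@@H](O)[C@]2(O3)[C@H](C)[C@H](O[Si](C)(C)C(C)(C)C)[C@@H]4OC(=O)C(C[N+](C)(C)C)[C@@H]4[C@]123.[I-] | intermediate (not isolated)
26 | α-methylene lactone (C11=C13) | CC5(C)O[C@H]1[C@@](C)(O5)[C@@H](O[Si](CC)(CC)CC)[C@@H](O)[C@]2(O3)[C@H](C)[C@H](O[Si](C)(C)C(C)(C)C)[C@@H]4OC(=O)C(=C)[C@@H]4[C@]123 | intermediate
27 | epoxy ketone acetonide: C2 ketone, C3–C8 epoxide, 9,10-acetonide, C1 OSiEt3 | CC5(C)O[C@H]1[C@@](C)(O5)[C@@H](O[Si](CC)(CC)CC)C(=O)[C@]2(O3)[C@H](C)[C@H](O[Si](C)(C)C(C)(C)C)[C@@H]4OC(=O)C(=C)[C@@H]4[C@]123 | intermediate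
28 | epoxy ketone triol: C1, C9 and C10 hydroxyls | O[C@H]1[C@@](C)(O)[C@@H](O)C(=O)[C@]2(O3)[C@H](C)[C@H](O[Si](C)(C)C(C)(C)C)[C@@H]4OC(=O)C(=C)[C@@H]4[C@]123 | intermediate
29 | C1 triethylsilyl ether of 28 | O[C@H]1[C@@](C)(O)[C@@H](O[Si](CC)(CC)CC)C(=O)[C@]2(O3)[C@H](C)[C@H](O[Si](C)(C)C(C)(C)C)[C@@H]4OC(=O)C(=C)[C@@H]4[C@]123 | intermediate (not isolated)
30 | precursor, C3–C8 epoxy decal-2-one: C1 OSiEt3, C9 OSitBuMe2, C10 OH, C5 OSitBuMe2, cis-fused α-methylene-6,12-lactone (C1 and epoxide configurations as expected, both lost later) | CC(C)(C)[Si](C)(C)O[C@H]1[C@@](C)(O)[C@@H](O[Si](CC)(CC)CC)C(=O)[C@]2(O3)[C@H](C)[C@H](O[Si](C)(C)C(C)(C)C)[C@@H]4OC(=O)C(=C)[C@@H]4[C@]123 | intermediate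
31 | C2 tosylhydrazone of 30 | CC(C)(C)[Si](C)(C)O[C@H]1[C@@](C)(O)[C@@H](O[Si](CC)(CC)CC)C(=NNS(=O)(=O)c5ccc(C)cc5)[C@]2(O3)[C@H](C)[C@H](O[Si](C)(C)C(C)(C)C)[C@@H]4OC(=O)C(=C)[C@@H]4[C@]123 | intermediate (not isolated)
32 | ten-membered cycloalkynone: C8 ketone, C2≡C3, C1 OSiEt3, C9 OSitBuMe2, C10 OH | CC(C)(C)[Si](C)(C)O[C@H]1[C@@](C)(O)[C@@H](O[Si](CC)(CC)CC)C#C[C@H](C)[C@H](O[Si](C)(C)C(C)(C)C)[C@@H]2OC(=O)C(=C)[C@@H]2C1=O | intermediate
33 | C8 alcohol (O8 syn to O9 in the zigzag sense) | CC(C)(C)[Si](C)(C)O[C@H]1[C@@](C)(O)[C@@H](O[Si](CC)(CC)CC)C#C[C@H](C)[C@H](O[Si](C)(C)C(C)(C)C)[C@@H]2OC(=O)C(=C)[C@@H]2[C@@H]1O | intermediate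
34 | angelic acid, (Z)-2-methylbut-2-enoic acid | C/C=C(/C)C(=O)O | starting material
35 | angelic 2,4,6-trichlorobenzoic anhydride | C/C=C(/C)C(=O)OC(=O)c1c(Cl)cc(Cl)cc1Cl | intermediate (not isolated)
36 | C8 angelate | CC(C)(C)[Si](C)(C)O[C@H]1[C@@](C)(O)[C@@H](O[Si](CC)(CC)CC)C#C[C@H](C)[C@H](O[Si](C)(C)C(C)(C)C)[C@@H]2OC(=O)C(=C)[C@@H]2[C@@H]1OC(=O)/C(C)=C\C | intermediate
37 | C1 propargylic alcohol | CC(C)(C)[Si](C)(C)O[C@H]1[C@@](C)(O)[C@@H](O)C#C[C@H](C)[C@H](O[Si](C)(C)C(C)(C)C)[C@@H]2OC(=O)C(=C)[C@@H]2[C@@H]1OC(=O)/C(C)=C\C | intermediate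
38 | ynone: C1 ketone conjugated to C2≡C3, free C10 hydroxyl | CC(C)(C)[Si](C)(C)O[C@H]1[C@@](C)(O)C(=O)C#C[C@H](C)[C@H](O[Si](C)(C)C(C)(C)C)[C@@H]2OC(=O)C(=C)[C@@H]2[C@@H]1OC(=O)/C(C)=C\C | intermediate (not isolated)
39 | furanone with C5 and C9 tert-butyldimethylsilyl ethers | C=C1C(=O)O[C@H]2[C@@H](O[Si](C)(C)C(C)(C)C)[C@@H](C)C3=CC(=O)[C@](C)(O3)[C@H](O[Si](C)(C)C(C)(C)C)[C@@H](OC(=O)/C(C)=C\C)[C@@H]12 | intermediate
40 | CNP0206920.1 | C=C1C(=O)O[C@H]2[C@@H](O)[C@@H](C)C3=CC(=O)[C@](C)(O3)[C@H](O)[C@@H](OC(=O)/C(C)=C\C)[C@@H]12 | target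

Total step count: 26.
Longest linear sequence: 25 steps (steps 1, 2 and 4–26).

Steps most likely to fail

Step 21 (fragmentation). The condensation at the C2 carbonyl, which sits between a silyloxy-bearing carbon and the fully substituted epoxide carbon, may be slow. Acid-induced opening of the epoxide or addition of the hydrazide to the methylene lactone could then take over. Fallback: setting out from 30, condensation with 1-amino-trans-2,3-diphenylaziridine under neutral conditions (CH2Cl2, 0 °C) gives the N-aziridinyl imine F1. It is isolated and warmed in toluene (60–80 °C), where it fragments without acid, with loss of trans-stilbene and N2. The route is rejoined at 32.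

Step 22 (C8 reduction). Hydride may reach C8 from the other face of the mobile ten-membered ring, or with poor facial selectivity. Fallback: setting out from 32, the alcohol formed by attack on the other face, the C8-epimeric alcohol F2, is esterified with angelic acid 34 under Mitsunobu conditions (PPh3, diisopropyl azodicarboxylate, toluene, 0 °C). The SN2 displacement inverts C8 while installing the ester, and the route is rejoined at 36.

Step 14 (C9 reduction). Hydride may be delivered to the wrong face of the C9 carbonyl, for example if the epoxide of step 13 has formed on the opposite face, giving the trans-9,10-diol. Fallback: setting out from 19, the order is inverted. Luche reduction (NaBH4, CeCl3·7H2O, MeOH, −78 °C) of the planar ene-dione, where only the pseudo-axial C10 silyl ether differentiates the faces of C9, gives the ene-diol F3. Hydroxyl-directed epoxidation of its tetrasubstituted alkene (VO(acac)2, tBuOOH, CH2Cl2, 0 °C) then gives 21, where the route is rejoined.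

Further compounds

F1 | step 21 | N-(trans-2,3-diphenylaziridin-1-yl)imine of 30 at C2 (aziridine racemic trans) | CC(C)(C)[Si](C)(C)O[C@H]1[C@@](C)(O)[C@@H](O[Si](CC)(CC)CC)C(=NN5C(c6ccccc6)C5c6ccccc6)[C@]2(O3)[C@H](C)[C@H](O[Si](C)(C)C(C)(C)C)[C@@H]4OC(=O)C(=C)[C@@H]4[C@]123
F2 | step 22 | C8-epimeric alcohol (C8 epimer of 33) | CC(C)(C)[Si](C)(C)O[C@H]1[C@@](C)(O)[C@@H](O[Si](CC)(CC)CC)C#C[C@H](C)[C@H](O[Si](C)(C)C(C)(C)C)[C@@H]2OC(=O)C(=C)[C@@H]2[C@H]1O
F3 | step 14 | ene-diol: C2 and C9 allylic hydroxyls on the C3=C8 alkene, C10 OSiMe3, C1 OSiEt3 | O[C@H]1[C@@](C)(O[Si](C)(C)C)[C@@H](O[Si](CC)(CC)CC)[C@@H](O)C=2[C@H](C)[C@H](O[Si](C)(C)C(C)(C)C)[C@@H]3OC(=O)C[C@@H]3C1=2
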